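Answer 3 questions on this flask from 2 earlier runs.

| flask | starting material | free catalyst | impurity | remark | time |
|---|---|---|---|---|---|
| grey | 0.20 mM | 9.5 µM | 2 µM | run made earlier |  |
| violet | 0.20 mM | 14 µM | 2 µM | run made earlier |  |
| flask | 0.20 mM | 19 µM | 2.0 µM |  | 1.0 h |

- grey (time / min: isomer of the product / %, target / %, starting material / %): 10.0: 39.5, 29.3, 31.4; 20.0: 47.6, 25.3, 26.6; 25.0: 48.7, 24.6, 26.0; 40.0: 48.2, 24.5, 25.8
- violet (time / min: isomer of the product / %, target / %, starting material / %): 10.0: 44.1, 27.4, 28.8; 20.0: 48.8, 24.0, 26.0; 25.0: 48.6, 25.2, 25.3; 40.0: 49.9, 25.0, 25.3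

(scatter of a reading: 0.5 percentage points)

1. ratio of isomer of the product to target at 0.40 s
2. ratio of isomer of the product to target at 1.0 h
3. which of isomer of the product and target there is more of at 1.0 h

- candidate steps: isomer of the product + free catalyst <-> starting material + free catalyst; free catalyst + impurity -> spent catalyst; 2 free catalyst <-> resting dimer; target -> over-reaction product; starting material + free catalyst <-> target + free catalyst; target + free catalyst <-> isomer of the product + free catalyst

Open a ledger of the starting material charged, using the last readings of each run, at 40.0 min. Grey books starting material 25.8 %, target 24.5 % and isomer of the product 48.2 %; violet books 25.3 %, 25.0 % and 49.9 %. Add each column: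

grey: 98.5 %
violet: 100.2 %

Grey falls short of 100 % and violet runs over, so these sums put no figure on over-reaction product.

Now divide the forward rate of target + free catalyst ⇌ isomer of the product by its backward rate. Both carry [free catalyst], so catalyst and time cancel, and at balance the quotient of the two entries is a constant (thermodynamic control). Read it from each run:

grey: 1.97
violet: 2.00
pooled: ρ = 1.98

Call ρ the plateau ratio, the isomer of the product booked per target at balance.

Grey's isomer of the product already reads 48.7 % and 48.2 % at 25.0 min and 40.0 min. The flask has twice grey's catalyst charge and runs for 1.0 h, longer than grey's last reading. So book the flask at ρ at 1.0 h, with isomer of the product ahead. Give no figure at 0.40 s: ρ describes balance, and no reading stands before 10.0 min.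

The forecast gives 0.1 at 0.40 s (range 0.001 to 0.5), 2 at 1.0 h and isomer of the product ahead: “This plateau is thermodynamic and independent of catalyst loading.”

The flask gives 0.0212 at 0.40 s and 2.00 at 1.0 h, with isomer of the product ahead.

    isomer of the product + free catalyst ⇌ starting material + free catalyst, rate k1*[free catalyst]*[isomer of the product] forward; the back reaction follows from the equilibrium constant (k = 96.0 L mol⁻¹ s⁻¹)
    free catalyst + impurity → spent catalyst (k = 3.00 × 10⁵ L mol⁻¹ s⁻¹)
    2 free catalyst ⇌ resting dimer (K = 77000 L mol⁻¹, k = 42000 L mol⁻¹ s⁻¹)
    target → over-reaction product (k = 1.30 × 10⁻⁵ s⁻¹)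
    starting material + free catalyst ⇌ target + free catalyst, rate k5*[starting material]*[free catalyst] forward; the back reaction follows from the equilibrium constant (K = 0.960, k = 9500 L mol⁻¹ s⁻¹)
    target + free catalyst ⇌ isomer of the product + free catalyst, rate k6*[free catalyst]*[target] forward; the back reaction follows from the equilibrium constant (K = 2.00, k = 420 L mol⁻¹ s⁻¹)

The flask's ledger at 1.0 h holds starting material 25.4 %, target 24.4 %, isomer of the product 48.9 % and a further entry of 1.21 % over-reaction product, which leaves the ratio practically where it stands. Multiply the flask's target by ρ to reckon 48.3 % of isomer of the product, beside the 48.9 % the flask holds. Carry ρ of 1.98 to the neighbour charged with 0.076 mM of free catalyst, which ends at a ratio of 2.00.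

The runs were computed from invented constants, and the scatter is random.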